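Readings and results are simulated with made-up constants; scatter was added.

There were 4 questions, and I wanted one quantity that would serve them all.

| setting | cedar | ash | birch | alder | gamma | beta | zeta |
|---|---|---|---|---|---|---|---|
| substrate | 5.0 × 10⁻⁴ M | 5.0 × 10⁻⁴ M | 5.0 × 10⁻⁴ M | 5.0 × 10⁻⁴ M | 5.0 × 10⁻⁴ M | 5.0 × 10⁻⁴ M | 5.0 × 10⁻⁴ M |
| partner | 0.35 mM | 0.35 mM | 0.35 mM | 0.52 mM | 0.350 mM | 0.350 mM | 0.350 mM (fed, over 2.5 min) |
| reagent | 0.75 mM | 0.50 mM | 1.1 mM | 0.75 mM | 0.750 mM | 0.750 mM (fed, over 2.5 min) | 0.750 mM |
| remark | run made earlier | run made earlier | run made earlier | run made earlier | everything together at the start | all else is in the flask from the start; the feed brings no volume worth counting | all else is in the flask from the start; the feed brings no volume worth counting |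
| time |  |  |  |  | 3.0 min | 3.0 min | 3.0 min |

- cedar (time / min: target / %): 0.167: 24.8; 0.500: 13.2; 0.833: 7.0; 1.33: 4.3; 2.00: 3.1; 2.50: 1.6; 3.00: 1.9
- ash (time / min: target / %): 0.417: 17.9; 0.833: 12.3; 1.33: 6.8; 1.50: 7.8; 2.00: 5.1; 2.50: 5.8; 3.00: 3.2
- birch (time / min: target / %): 0.417: 16.1; 0.833: 5.6; 1.33: 0.3; 1.50: 1.3; 2.00: 0.4; 2.50: 1.2; 3.00: 0.8
- alder (time / min: target / %): 0.667: 16.9; 1.33: 10.2; 2.00: 6.5; 2.50: 5.1; 3.00: 1.9

(each reading ± 1 percentage point)

* the flask with the highest amount of target, in percent of the substrate charged ("all alike" if they lie within 1.5 percentage points) (gamma / beta / zeta / all alike)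
* final target, as a percentage of the substrate charged, in gamma
* final target, as a percentage of the substrate charged, in beta
* final target, as a percentage of the substrate charged, in zeta

- for target the idle adduct is counted in
- what was read earlier has a scatter of 1 percentage point, one standard deviation
- reactions considered so far: substrate + reagent -> open intermediate; reagent + partner -> second intermediate; open intermediate + second intermediate -> target; 2 second intermediate -> homo product; target -> over-reaction product; partner + target <-> idle adduct

I ran gamma, which has cedar's charge, in slow motion. In the first instants reagent has two takers: substrate, which becomes open intermediate, and partner, which becomes second intermediate. Those two then join to target. Each reagent serves once, and 0.750 mM faces 0.850 mM of takers, so reagent is the limiting reagent. That gap is 0.100 mM: the shortfall, substrate plus partner charged less reagent charged. When the last reagent has reacted, that gap stands as unreacted substrate or partner, bound partner included.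

In the middle, target decays. Cedar read 24.8% at 0.167 min but 7.0% at 0.833 min, a loss of about 1.90 /min as read from two scattered points. Target passes into over-reaction product, yet partner can hold it as idle adduct, which the readings count as target.

So I asked where the shortfall stands. At 2.00 min, birch, with reagent over by 0.250 mM, read 0.4%. Cedar read 3.1%, while ash, short by 0.350 mM, read 5.1%, and alder, short by 0.270 mM, read 6.5%. In zeta, reagent meets substrate first while partner arrives over 2.5 min, so I expected the shortfall to end up as partner. In gamma and beta the takers compete, so it should split. I committed to zeta as highest, with gamma near cedar's 1.9%.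

The forecast differed: beta highest, with 2% in gamma, 16% in beta and 8% in zeta, holding that “slow reagent feed keeps free reagent low”.

The flasks gave 0.641% in gamma, 6.22% in beta and 10.5% in zeta, so zeta stood highest.

    substrate + reagent → open intermediate (k = 529 /M/s)
    reagent + partner → second intermediate (k = 2220 /M/s)
    open intermediate + second intermediate → target (k = 2110 /M/s)
    2 second intermediate → homo product (k = 1250 /M/s)
    target → over-reaction product (k = 0.0551 /s)
    partner + target ⇌ idle adduct, settled at all times (K = 1.00 × 10⁵ /M)

Left for 30.0 min, zeta held 0.100 mM of partner, the shortfall of 0.100 mM over again. Gamma held 0.0252 mM of partner and 0.0748 mM of substrate. The largest single effect in zeta's lead over gamma is the association of partner and target to idle adduct: with that association taken away, the lead fell from 9.9 percentage points to 0.36 points.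

The neighbour of gamma charged with 1.40 mM of partner has a shortfall of 1.15 mM, so I expected plenty of free partner and target held as adduct. It kept 47.3% of its partner charge and gave 12.5% target, nearly all of it idle adduct.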